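**Strategy.** Everything rests on storing C5, C6 and the chain carbons C1'–C3' of the target as a cyclopentene that hangs on nitrogen. One ruthenium-catalysed cascade opens this carbocycle, closes the piperidine (ring A) by forming the C4=C5 bond from the vinyl group on C3, and joins the released alkylidene at C3' to dodec-11-en-2-one (C3'=C4'). The feature exploited is this five-carbon string C5–C6–C1'–C2'–C3', branching at the nitrogen-bearing carbon C6. The precursor is the O-TBS ether of threo-(2R,3R)-2-aminopent-4-en-3-ol carrying an (S)-cyclopent-2-enyl group on nitrogen, run as its ammonium tosylate. Hydrogenation, desilylation and O-acetylation under acid complete the route.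

Key step: step 7

Assumption: the (R,R)-enantiomer of the ligand in step 5 is taken to direct nitrogen to the allyl terminus that gives the (S) centre; if a first run shows the opposite sense, the (S,S)-ligand is used under the same conditions.

Remark: the C3'=C4' alkene of 14 may form as an E/Z mixture, which does not matter because step 8 saturates it. Sulfonyl hydrazide sources of diimide are avoided for that saturation because they would condense with the methyl ketone.

**Step 1**
Reactants: 1 methyl N-(tert-butoxycarbonyl)-D-alaninate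
Product: 3 tert-butyl N-[(2R,3R)-3-hydroxypent-4-en-2-yl]carbamate, via N-Boc-D-alaninal 2 (not isolated)
Conditions: iBu2AlH, CH2Cl2/toluene, −78 °C; then CH2=CHMgBr (excess), THF, −78 to −20 °C; aq. Rochelle salt; chromatography
Reagents that add atoms: vinylmagnesium bromide, C=C[Mg]Br
Why: Half-reduction of the ester gives the aldehyde held as its aluminium hemiacetal, which keeps the α-centre intact, and the Grignard addition that follows is expected to run under Cram-chelate control (carbamate nitrogen and carbonyl oxygen on one metal) to favour the threo (3R) alcohol, the erythro epimer being removed by chromatography.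

**Step 2**
Reactants: 3 tert-butyl N-[(2R,3R)-3-hydroxypent-4-en-2-yl]carbamate
Product: 5 (2R,3R)-3-(tert-butyldimethylsilyloxy)pent-4-en-2-amine, via silyl carbamate 4 (not isolated)
Conditions: TBSOTf (2.5 equiv), 2,6-lutidine, CH2Cl2, 0 °C to rt; then MeOH, aq. K2CO3, rt
Reagents that add atoms: tert-butyldimethylsilyl trifluoromethanesulfonate, CC(C)(C)[Si](C)(C)OS(=O)(=O)C(F)(F)F
Why: The silyl triflate silylates the alcohol and, in excess, turns the Boc group into a silyl carbamate with loss of 2-methylpropene (Ohfune-type Boc cleavage), which aqueous carbonate then decarboxylates to the free amine without protic acid, so the allylic silyl ether and both stereocentres stay untouched.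

**Step 3**
Reactants: 6 cyclopent-2-en-1-one
Product: 7 cyclopent-2-en-1-ol (racemic)
Conditions: NaBH4, CeCl3·7H2O, MeOH, 0 °C
Reagents that add atoms: none
Why: Luche reduction, in which the cerium salt steers borohydride to 1,2-addition; the racemate suffices because step 5 passes through a symmetric allyl complex.

**Step 4**
Reactants: 7 cyclopent-2-en-1-ol (racemic)
Product: 8 cyclopent-2-en-1-yl methyl carbonate (racemic)
Conditions: ClCO2Me, pyridine, CH2Cl2, 0 °C to rt
Reagents that add atoms: methyl chloroformate, COC(=O)Cl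
Why: Plain O-acylation of a secondary alcohol with a chloroformate installs the carbonate leaving group needed for allylic substitution without added base.

**Step 5**
Reactants: 5 (2R,3R)-3-(tert-butyldimethylsilyloxy)pent-4-en-2-amine; 8 cyclopent-2-en-1-yl methyl carbonate (racemic)
Product: 9 (2R,3R)-3-(tert-butyldimethylsilyloxy)-N-[(1S)-cyclopent-2-en-1-yl]pent-4-en-2-amine
Conditions: Pd2(dba)3·CHCl3 (cat.), (1R,2R)-N,N'-bis[2-(diphenylphosphino)benzoyl]cyclohexane-1,2-diamine (Trost ligand, cat.), CH2Cl2, rt
Reagents that add atoms: none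
Why: Tsuji–Trost asymmetric allylic amination, in which zerovalent palladium ionises either enantiomer of 8 to the same meso π-allyl complex and the chiral pocket of the ligand directs the primary amine to one allyl terminus, setting the (S) centre that becomes C6, while the bulk of the secondary amine formed prevents a second allylation.

**Step 6**
Reactants: 10 undec-10-enoyl chloride
Product: 11 dodec-11-en-2-one
Conditions: MeMgBr (1.1 equiv), Fe(acac)3 (3 mol%), THF, −78 °C
Reagents that add atoms: methylmagnesium bromide, C[Mg]Br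
Why: Iron-catalysed cross-coupling of a Grignard reagent with an acid chloride is much faster at −78 °C than addition to the ketone formed, and the terminal alkene is inert.

**Step 7**
Reactants: 9 (2R,3R)-3-(tert-butyldimethylsilyloxy)-N-[(1S)-cyclopent-2-en-1-yl]pent-4-en-2-amine; 11 dodec-11-en-2-one
Product: 14 (2R,3R,6S)-3-(tert-butyldimethylsilyloxy)-2-methyl-6-[(E)-13-oxotetradec-3-enyl]-1,2,3,6-tetrahydropyridine, via ammonium tosylate 12 (not isolated), via tetrahydropyridinium tosylate 13 (not isolated)
Conditions: TsOH·H2O (1.0 equiv), CH2Cl2, rt; then 11 (about 4 equiv), RuCl2(H2IMes)(=CH-C6H4-O-iPr) (second-generation Hoveyda–Grubbs catalyst, 5–10 mol%), CH2Cl2 (dilute), 40 °C; aq. NaOH work-up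
Reagents that add atoms: none
Why: A ruthenium alkylidene (formed at the terminal alkene of 11 or at the vinyl group of 12) adds to the strained cyclopentene double bond by [2+2] cycloaddition, cycloreversion opens the carbocycle, and the carbene so placed engages the remaining alkene, so that the C4=C5 bond closes ring A while the alkylidene at C3' is capped by cross-metathesis with the excess of 11; the closest known reaction type is the ring-rearrangement metathesis of N-alkenyl cycloalkenylamines run in tandem with cross-metathesis. Ring A closes in ring-closing-metathesis mode as a six-membered ring between the vinyl CH on C3 and the ring-alkene CH next to the nitrogen-bearing carbon. No stereocentre is made: C2, C3 and the former cyclopentenyl carbon (C6) have no bond broken, so the all-cis array is carried over unchanged. The selectivity needed is closure of the six-membered ring only and capture of the chain alkylidene by 11 instead of by a second molecule of substrate; the two reacting alkene carbons are joined through C3, C2, N and C6, which allows no other small ring, and dilution together with the excess of 11 favours the crossed product. Protonation of nitrogen as the tosylate keeps the amine from binding ruthenium, and release of ring strain with loss of ethene drives the sequence forward. The geometry of the C3'=C4' alkene is irrelevant because step 8 removes it.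

**Step 8**
Reactants: 14 (2R,3R,6S)-3-(tert-butyldimethylsilyloxy)-2-methyl-6-[(E)-13-oxotetradec-3-enyl]-1,2,3,6-tetrahydropyridine
Product: 15 (2R,3R,6S)-3-(tert-butyldimethylsilyloxy)-2-methyl-6-(13-oxotetradecyl)piperidine
Conditions: H2 (1 atm), Pd/C (10%), EtOAc, rt
Reagents that add atoms: none
Why: Heterogeneous catalytic hydrogenation saturates the ring alkene and the chain alkene, whatever its geometry, while the dialkyl ketone, the silyl ether and the three stereocentres, none of which is touched, remain.

**Step 9**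
Reactants: 15 (2R,3R,6S)-3-(tert-butyldimethylsilyloxy)-2-methyl-6-(13-oxotetradecyl)piperidine
Product: 16 (−)-spectaline, (2R,3R,6S)-2-methyl-6-(13-oxotetradecyl)piperidin-3-ol
Conditions: Bu4NF, THF, rt to 45 °C; aqueous work-up
Reagents that add atoms: none
Why: Fluoride-induced cleavage of the Si–O bond frees the C3 hydroxyl under conditions to which the secondary amine and the ketone are indifferent.

**Step 10**
Reactants: 16 (−)-spectaline, (2R,3R,6S)-2-methyl-6-(13-oxotetradecyl)piperidin-3-ol
Product: 19 (−)-3-O-acetylspectaline, (2R,3R,6S)-2-methyl-6-(13-oxotetradecyl)piperidin-3-yl acetate, via spectalinium trifluoroacetate 17 (not isolated), via O-acetylspectalinium trifluoroacetate 18 (not isolated)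
Conditions: CF3CO2H, 0 °C; AcCl (about 5 equiv), 0 °C to rt; evaporate; cold aq. NaHCO3/CH2Cl2
Reagents that add atoms: acetyl chloride, CC(=O)Cl
Why: Chemoselective O-acylation of an amino alcohol under acidic conditions, in which nitrogen is fully protonated and inert in trifluoroacetic acid, acetyl chloride esterifies the C3 hydroxyl with retention, and cold hydrogencarbonate then liberates the free base.

**Compound list**
1 | methyl N-(tert-butoxycarbonyl)-D-alaninate | C[C@@H](NC(=O)OC(C)(C)C)C(=O)OC | starting material
2 | N-Boc-D-alaninal, tert-butyl N-[(2R)-1-oxopropan-2-yl]carbamate (held as its aluminium hemiacetal) | C[C@@H](NC(=O)OC(C)(C)C)C=O | intermediate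
3 | tert-butyl N-[(2R,3R)-3-hydroxypent-4-en-2-yl]carbamate | C=C[C@@H](O)[C@@H](C)NC(=O)OC(C)(C)C | intermediate
4 | tert-butyldimethylsilyl N-[(2R,3R)-3-(tert-butyldimethylsilyloxy)pent-4-en-2-yl]carbamate | C=C[C@@H](O[Si](C)(C)C(C)(C)C)[C@@H](C)NC(=O)O[Si](C)(C)C(C)(C)C | intermediate
5 | (2R,3R)-3-(tert-butyldimethylsilyloxy)pent-4-en-2-amine | C=C[C@@H](O[Si](C)(C)C(C)(C)C)[C@@H](C)N | intermediate
6 | cyclopent-2-en-1-one | O=C1C=CCC1 | starting material
7 | cyclopent-2-en-1-ol (racemic) | OC1C=CCC1 | intermediate
8 | cyclopent-2-en-1-yl methyl carbonate (racemic) | COC(=O)OC1C=CCC1 | intermediate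
9 | (2R,3R)-3-(tert-butyldimethylsilyloxy)-N-[(1S)-cyclopent-2-en-1-yl]pent-4-en-2-amine | C=C[C@@H](O[Si](C)(C)C(C)(C)C)[C@@H](C)N[C@@H]1C=CCC1 | intermediate
10 | undec-10-enoyl chloride | C=CCCCCCCCCC(=O)Cl | starting material
11 | dodec-11-en-2-one | CC(=O)CCCCCCCCC=C | intermediate
12 | 4-methylbenzenesulfonate salt of 9 | C=C[C@@H](O[Si](C)(C)C(C)(C)C)[C@@H](C)[NH2+][C@@H]1C=CCC1.Cc1ccc(cc1)S(=O)(=O)[O-] | intermediate
13 | 4-methylbenzenesulfonate salt of 14 | CC(=O)CCCCCCCC/C=C/CC[C@H]1C=C[C@@H](O[Si](C)(C)C(C)(C)C)[C@@H](C)[NH2+]1.Cc1ccc(cc1)S(=O)(=O)[O-] | intermediate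
14 | (2R,3R,6S)-3-(tert-butyldimethylsilyloxy)-2-methyl-6-[(E)-13-oxotetradec-3-enyl]-1,2,3,6-tetrahydropyridine | CC(=O)CCCCCCCC/C=C/CC[C@H]1C=C[C@@H](O[Si](C)(C)C(C)(C)C)[C@@H](C)N1 | intermediate
15 | (2R,3R,6S)-3-(tert-butyldimethylsilyloxy)-2-methyl-6-(13-oxotetradecyl)piperidine | CC(=O)CCCCCCCCCCCC[C@H]1CC[C@@H](O[Si](C)(C)C(C)(C)C)[C@@H](C)N1 | intermediate
16 | (−)-spectaline, (2R,3R,6S)-2-methyl-6-(13-oxotetradecyl)piperidin-3-ol | CC(=O)CCCCCCCCCCCC[C@H]1CC[C@@H](O)[C@@H](C)N1 | intermediate
17 | spectalinium trifluoroacetate | CC(=O)CCCCCCCCCCCC[C@H]1CC[C@@H](O)[C@@H](C)[NH2+]1.[O-]C(=O)C(F)(F)F | intermediate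
18 | O-acetylspectalinium trifluoroacetate | CC(=O)CCCCCCCCCCCC[C@H]1CC[C@@H](OC(C)=O)[C@@H](C)[NH2+]1.[O-]C(=O)C(F)(F)F | intermediate
19 | (−)-3-O-acetylspectaline, (2R,3R,6S)-2-methyl-6-(13-oxotetradecyl)piperidin-3-yl acetate | CC(=O)CCCCCCCCCCCC[C@H]1CC[C@@H](OC(C)=O)[C@@H](C)N1 | target

**Step count.** Total: 10 steps. Longest linear sequence: 7 steps (steps 1, 2, 5, 7, 8, 9, 10; the branch through steps 3 and 4 is equally long).

**Steps most likely to fail**

Step 7. Ruthenium may be tied up by nitrogen that is not fully protonated. The cascade may stop after ring rearrangement, so that the cross-coupling leg stays incomplete. Self-metathesis of 11 may outrun the crossed reaction. The fallback sets out from 9 and comes back at 14; it masks nitrogen covalently and splits the cascade into two separate metatheses. Trifluoroacetic anhydride and pyridine in CH2Cl2 should convert 9 into 2,2,2-trifluoro-N-[(2R,3R)-3-(tert-butyldimethylsilyloxy)pent-4-en-2-yl]-N-[(1S)-cyclopent-2-en-1-yl]acetamide F1. With RuCl2(H2IMes)(=CH-C6H4-O-iPr) in CH2Cl2 under ethene, the neutral amide should undergo ring rearrangement alone to 1-[(2R,3R,6S)-6-(but-3-enyl)-3-(tert-butyldimethylsilyloxy)-2-methyl-3,6-dihydro-2H-pyridin-1-yl]-2,2,2-trifluoroethanone F2. A separate cross-metathesis of this terminal alkene with an excess of 11 and the same catalyst should give 1-[(2R,3R,6S)-3-(tert-butyldimethylsilyloxy)-2-methyl-6-[(E)-13-oxotetradec-3-enyl]-3,6-dihydro-2H-pyridin-1-yl]-2,2,2-trifluoroethanone F3. K2CO3 in aqueous methanol then cleaves the trifluoroacetamide to 14.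

Step 5. The hindered neutral amine may capture the allyl complex slowly inside the ligand pocket. Mismatched double stereodifferentiation may also give poor control at the future C6. The fallback sets out from 5 and comes back at 9; it changes the nucleophile to a sulfonamide anion, the class for which this asymmetric allylation of five-ring carbonates is best established. 2-Nitrobenzenesulfonyl chloride and Et3N in CH2Cl2 should give N-[(2R,3R)-3-(tert-butyldimethylsilyloxy)pent-4-en-2-yl]-2-nitrobenzenesulfonamide F4. Allylation with 8 under Pd2(dba)3·CHCl3 and the same chiral ligand should give N-[(1S)-cyclopent-2-en-1-yl]-N-[(2R,3R)-3-(tert-butyldimethylsilyloxy)pent-4-en-2-yl]-2-nitrobenzenesulfonamide F5. Thiophenol and K2CO3 in DMF (Fukuyama deprotection) then release 9.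

Step 1. The vinyl addition may show poor facial selectivity, giving threo and erythro alcohols that are hard to separate, and C2 may partly epimerise. The fallback sets out from 1 and comes back at 3; it places C3 under catalyst control.
- MeNH(OMe)·HCl and iPrMgCl in THF at −20 °C should give tert-butyl N-[(2R)-1-[methoxy(methyl)amino]-1-oxopropan-2-yl]carbamate F6.
- Lithium (trimethylsilyl)acetylide in THF at −78 °C should give tert-butyl N-[(2R)-3-oxo-5-(trimethylsilyl)pent-4-yn-2-yl]carbamate F7.
- Noyori asymmetric transfer hydrogenation with RuCl(p-cymene)[(S,S)-TsDPEN] in iPrOH, the catalyst enantiomer expected to deliver the (3R) carbinol, should give tert-butyl N-[(2R,3R)-3-hydroxy-5-(trimethylsilyl)pent-4-yn-2-yl]carbamate F8.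
- K2CO3 in MeOH removes the silyl group to give tert-butyl N-[(2R,3R)-3-hydroxypent-4-yn-2-yl]carbamate F9.
- Semi-hydrogenation over Lindlar catalyst (Pd/CaCO3 poisoned with Pb(OAc)2, quinoline) then gives 3.

**Further compounds**
F1 | step 7 | 2,2,2-trifluoro-N-[(2R,3R)-3-(tert-butyldimethylsilyloxy)pent-4-en-2-yl]-N-[(1S)-cyclopent-2-en-1-yl]acetamide | C=C[C@@H](O[Si](C)(C)C(C)(C)C)[C@@H](C)N(C(=O)C(F)(F)F)[C@@H]1C=CCC1
F2 | step 7 | 1-[(2R,3R,6S)-6-(but-3-enyl)-3-(tert-butyldimethylsilyloxy)-2-methyl-3,6-dihydro-2H-pyridin-1-yl]-2,2,2-trifluoroethanone | C=CCC[C@H]1C=C[C@@H](O[Si](C)(C)C(C)(C)C)[C@@H](C)N1C(=O)C(F)(F)F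
F3 | step 7 | 1-[(2R,3R,6S)-3-(tert-butyldimethylsilyloxy)-2-methyl-6-[(E)-13-oxotetradec-3-enyl]-3,6-dihydro-2H-pyridin-1-yl]-2,2,2-trifluoroethanone | CC(=O)CCCCCCCC/C=C/CC[C@H]1C=C[C@@H](O[Si](C)(C)C(C)(C)C)[C@@H](C)N1C(=O)C(F)(F)F
F4 | step 5 | N-[(2R,3R)-3-(tert-butyldimethylsilyloxy)pent-4-en-2-yl]-2-nitrobenzenesulfonamide | C=C[C@@H](O[Si](C)(C)C(C)(C)C)[C@@H](C)NS(=O)(=O)c1ccccc1[N+](=O)[O-]
F5 | step 5 | N-[(1S)-cyclopent-2-en-1-yl]-N-[(2R,3R)-3-(tert-butyldimethylsilyloxy)pent-4-en-2-yl]-2-nitrobenzenesulfonamide | C=C[C@@H](O[Si](C)(C)C(C)(C)C)[C@@H](C)N([C@@H]1C=CCC1)S(=O)(=O)c1ccccc1[N+](=O)[O-]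
F6 | step 1 | tert-butyl N-[(2R)-1-[methoxy(methyl)amino]-1-oxopropan-2-yl]carbamate | C[C@@H](NC(=O)OC(C)(C)C)C(=O)N(C)OC
F7 | step 1 | tert-butyl N-[(2R)-3-oxo-5-(trimethylsilyl)pent-4-yn-2-yl]carbamate | C[C@@H](NC(=O)OC(C)(C)C)C(=O)C#C[Si](C)(C)C
F8 | step 1 | tert-butyl N-[(2R,3R)-3-hydroxy-5-(trimethylsilyl)pent-4-yn-2-yl]carbamate | C[Si](C)(C)C#C[C@@H](O)[C@@H](C)NC(=O)OC(C)(C)C
F9 | step 1 | tert-butyl N-[(2R,3R)-3-hydroxypent-4-yn-2-yl]carbamate | C#C[C@@H](O)[C@@H](C)NC(=O)OC(C)(C)C
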